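**Retrosynthetic overview**
1. Lehualide K ⇒ oxidative S–S coupling of two C10 thiols ⇒ thioacetate ⇒ anti-Markovnikov thiol–ene on 6-(dec-9-enyl)-3,4-dimethoxy-5-methyl-2-pyranone.
2. Pyranone ⇒ enolate O-methylation and enol lactonisation (O1–C2 bond) of acyclic methyl 3-methoxy-4-methyl-2,5-dioxopentadec-14-enoate. The C4-OMe is already in place, so there is no α/γ-pyrone methylation ambiguity.
3. Key C5–C6 bond (pyranone numbering) ⇒ Stetter reaction: undec-10-enal as acyl anion (Breslow enaminol) plus the β-carbon of methyl 3-methoxy-2-oxopent-3-enoate. Both carbons are natively electrophilic.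
4. Acceptor ⇒ α-metalated allyl methyl ether plus dimethyl oxalate.
5. Ring order: the 2-pyranone is the only ring type. It is closed once (step 3), and the two copies are joined in the last step.

Assumption: the SMILES holds no stereocentre and no stereogenic double bond, so lehualide K is achiral and needs no enantiocontrol. The transient stereocentres in 4 and 8 are erased later.

**Step 1**
Reactants: 1 allyl methyl ether; 2 dimethyl oxalate
Product: 5 methyl (Z)-3-methoxy-2-oxopent-3-enoate, via 1-methoxyallyllithium 3 (not isolated), via deconjugated keto ester 4 (not isolated)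
Conditions: s-BuLi (1.0 equiv), THF, −78 °C, 30 min; cannulate into 2 (3 equiv), THF, −78 °C; AcOH quench; crude + Et3N (10 mol %), CH2Cl2, rt
Reagents that add atoms: none
Why: Metalation of the allyl ether gives the oxygen-stabilised allyl anion 3, which attacks carbonyl electrophiles mainly through its oxygen-bearing carbon, so nucleophilic acyl substitution on excess cold oxalate stops at mono-addition to give 4, whose doubly activated C3–H lets catalytic Et3N move the alkene into conjugation (prototropic isomerisation) to the more stable Z enone 5, leaving no lasting stereocentre.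

**Step 2 (key step)**
Reactants: 5 methyl (Z)-3-methoxy-2-oxopent-3-enoate; 6 undec-10-enal
Product: 8 methyl 3-methoxy-4-methyl-2,5-dioxopentadec-14-enoate, via Breslow enaminol 7 (not isolated)
Conditions: 3-benzyl-5-(2-hydroxyethyl)-4-methylthiazolium chloride (20 mol %), Et3N (40 mol %), 1,4-dioxane, 70 °C, Ar; 6 (1.5 equiv) added by syringe pump
Reagents that add atoms: none
Why: Proposed new method: a Stetter reaction in which the thiazol-2-ylidene turns the aldehyde carbon of 6 into the nucleophilic enaminol 7 (acyl anion equivalent), which adds to the β-carbon of 5, an acceptor that is trisubstituted and carries a donor α-OMe but keeps a low LUMO through the vicinal keto ester, while competing 1,2-addition to the keto group (cross-benzoin) and acyloin formation are reversible at 70 °C and the conjugate addition is made irreversible by proton transfer and catalyst release; the closest known reaction type is the thiazolium-catalysed Stetter addition of aliphatic aldehydes to β-substituted enones and β,γ-unsaturated α-keto esters, and the two new stereocentres form as a racemic diastereomer mixture that step 3 erases.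

**Step 3**
Reactants: 8 methyl 3-methoxy-4-methyl-2,5-dioxopentadec-14-enoate
Product: 10 6-(dec-9-en-1-yl)-3,4-dimethoxy-5-methyl-2H-pyran-2-one, via dimethoxy enoate 9 (not isolated)
Conditions: Me2SO4 (1.1 equiv), K2CO3 (2 equiv), MeCN, 0 °C to rt; then DBU (0.5 equiv), 60 °C
Reagents that add atoms: dimethyl sulfate, COS(=O)(=O)OC
Why: The C3–H next to the keto ester is by far the most acidic site, so its enolate is O-methylated first (hard electrophile, fully substituted carbon), which removes both the electrophilic ketone (no cyclopentenone aldol) and the β-methoxy ketone motif (no E1cB loss of MeOH), and DBU then forms the extended dienolate of 9, which equilibrates E/Z and closes through the ketone oxygen onto the ester (enol lactonisation by addition–elimination) to the conjugated 2-pyranone, erasing both stereocentres.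

**Step 4**
Reactants: 10 6-(dec-9-en-1-yl)-3,4-dimethoxy-5-methyl-2H-pyran-2-one; 11 thioacetic acid
Product: 12 6-(10-acetylsulfanyldecyl)-3,4-dimethoxy-5-methyl-2H-pyran-2-one
Conditions: 11 (3 equiv), AIBN (10 mol %), toluene, 80 °C
Reagents that add atoms: none
Why: Radical thiol–ene reaction (anti-Markovnikov hydrothiolation) in which the acetylthiyl radical adds to the terminal CH2 and the secondary radical abstracts H from AcSH, whereas the tetrasubstituted pyranone double bonds add thiyl radicals only reversibly and thermal initiation avoids pyranone photochemistry.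

**Step 5**
Reactants: 12 6-(10-acetylsulfanyldecyl)-3,4-dimethoxy-5-methyl-2H-pyran-2-one (2 equiv)
Product: 14 lehualide K, via free thiol 13 (not isolated)
Conditions: HCl (1.25 M in MeOH), 50 °C, Ar; cool to rt, then I2 (0.5 equiv per thiol, titrated to persistent colour), MeOH–CH2Cl2; aq Na2S2O3/NaHCO3 work-up
Reagents that add atoms: none
Why: Acid-catalysed methanolysis (transesterification) cleaves the thioester without the alkoxide that could open the pyranone, and iodine then oxidises thiol 13 to the symmetrical disulfide (oxidative S–S coupling), with no stereocentre involved.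

**Compound list**
1 | allyl methyl ether (3-methoxyprop-1-ene) | C=CCOC | starting material
2 | dimethyl oxalate | COC(=O)C(=O)OC | starting material
3 | 1-methoxyallyllithium (delocalised allyl anion, drawn α-lithiated) | [Li]C(OC)C=C | intermediate
4 | methyl 3-methoxy-2-oxopent-4-enoate (racemic) | C=CC(OC)C(=O)C(=O)OC | intermediate
5 | methyl (Z)-3-methoxy-2-oxopent-3-enoate (Z major; alkene geometry has no consequence later) | C/C=C(\OC)C(=O)C(=O)OC | intermediate
6 | undec-10-enal | C=CCCCCCCCCC=O | starting material
7 | Breslow enaminol, 1-[3-benzyl-5-(2-hydroxyethyl)-4-methylthiazol-2(3H)-ylidene]undec-10-en-1-ol | C=CCCCCCCCCC(O)=C1SC(CCO)=C(C)N1Cc1ccccc1 | intermediate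
8 | methyl 3-methoxy-4-methyl-2,5-dioxopentadec-14-enoate (racemic diastereomer mixture, keto/enol) | C=CCCCCCCCCC(=O)C(C)C(OC)C(=O)C(=O)OC | intermediate
9 | methyl 2,3-dimethoxy-4-methyl-5-oxopentadeca-2,14-dienoate (E/Z mixture at C2=C3, racemic) | C=CCCCCCCCCC(=O)C(C)C(OC)=C(OC)C(=O)OC | intermediate
10 | 6-(dec-9-en-1-yl)-3,4-dimethoxy-5-methyl-2H-pyran-2-one | C=CCCCCCCCCc1oc(=O)c(OC)c(OC)c1C | intermediate
11 | thioacetic acid | CC(=O)S | starting material
12 | 6-(10-acetylsulfanyldecyl)-3,4-dimethoxy-5-methyl-2H-pyran-2-one | CC(=O)SCCCCCCCCCCc1oc(=O)c(OC)c(OC)c1C | intermediate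
13 | 3,4-dimethoxy-5-methyl-6-(10-sulfanyldecyl)-2H-pyran-2-one | SCCCCCCCCCCc1oc(=O)c(OC)c(OC)c1C | intermediate
14 | lehualide K, bis[10-(3,4-dimethoxy-5-methyl-2-oxo-2H-pyran-6-yl)decyl] disulfide (achiral) | COc1c(C)c(CCCCCCCCCCSSCCCCCCCCCCc2oc(=O)c(OC)c(OC)c2C)oc(=O)c1OC | target

**Total step count:** 5. **Longest linear sequence:** 5 (1 → 5 → 8 → 10 → 12 → 14). Compounds 2, 6 and 11 are bought.

**Three steps most likely to fail**

Step 2 (Stetter on the captodative, β-substituted acceptor). The addition may be too slow, and acyloin or cross-benzoin products or self-condensation of 5 may take over.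
The fallback sets out from 5 and 6 and comes back at 8. It replaces the closed-shell acyl anion by a nucleophilic acyl radical. (n-Bu4N)4[W10O32] (2 mol %) in MeCN under 390 nm light abstracts the aldehyde hydrogen of 6. The acyl radical adds to the β-carbon of 5, where the α-OMe/α-acyl pair now helps by giving a captodatively stabilised radical. Back hydrogen transfer from the reduced polyoxometalate then delivers 8. This way makes no compound outside the list (F0).

Step 3 (methylation and lactonisation). C-methylation, loss of MeOH, furan formation or cyclopentenone formation may compete.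
The fallback sets out from 8 and comes back at 10. It closes the ring first, under acylating rather than basic alkylating conditions.
- Brief LiOH (1.05 equiv) in THF–H2O at 0 °C saponifies the very reactive α-keto ester to 3-methoxy-4-methyl-2,5-dioxopentadec-14-enoic acid F1.
- Ac2O with NaOAc at 60 °C activates the acid as a mixed anhydride. The ketone is enol-lactonised and the resulting 3-hydroxy group is capped, giving 6-(dec-9-en-1-yl)-4-methoxy-5-methyl-2-oxo-2H-pyran-3-yl acetate F2.
- K2CO3 in MeOH at 0 °C removes the acetate to give 6-(dec-9-en-1-yl)-3-hydroxy-4-methoxy-5-methyl-2H-pyran-2-one F3.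
- The single acidic OH of F3 is methylated with Me3SiCHN2 in toluene–MeOH to give 10.

Step 1 (α- versus γ-acylation of the allyl anion, over-addition, proton transfer from 4).
The fallback sets out from 2 and comes back at 5. It builds the alkene by olefination instead of allyl-anion acylation.
- Diethyl (methoxymethyl)phosphonate is lithiated with LiN(i-Pr)2 in THF at −78 °C and acylated with 2. This gives methyl 3-(diethoxyphosphoryl)-3-methoxy-2-oxopropanoate F4.
- F4 undergoes a Horner–Wadsworth–Emmons reaction with acetaldehyde (LiCl, i-Pr2NEt, MeCN, 0 °C to rt) to give 5 directly, with no regiochemical issue.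

**Further compounds**
F0 | step 2 | none | none
F1 | step 3 | 3-methoxy-4-methyl-2,5-dioxopentadec-14-enoic acid (racemic diastereomer mixture) | C=CCCCCCCCCC(=O)C(C)C(OC)C(=O)C(=O)O
F2 | step 3 | 6-(dec-9-en-1-yl)-4-methoxy-5-methyl-2-oxo-2H-pyran-3-yl acetate | C=CCCCCCCCCc1oc(=O)c(OC(C)=O)c(OC)c1C
F3 | step 3 | 6-(dec-9-en-1-yl)-3-hydroxy-4-methoxy-5-methyl-2H-pyran-2-one | C=CCCCCCCCCc1oc(=O)c(O)c(OC)c1C
F4 | step 1 | methyl 3-(diethoxyphosphoryl)-3-methoxy-2-oxopropanoate (racemic) | CCOP(=O)(OCC)C(OC)C(=O)C(=O)OC
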